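If each initiator began one chain, I could have reckoned these two flasks at the bench in a single line.

    monomer in chains + living end → free monomer + living end, rate k1*[living end] as long as [monomer in chains] is above zero (k1 = 0.00106 /s)
    2 initiator → spent initiator (k2 = 19.0 /M/s)
    free monomer → decomposition product (k3 = 3.34 × 10⁻⁷ /s)
    free monomer + initiator → living end + monomer in chains (k4 = 0.0159 /M/s)
    free monomer + living end → monomer in chains + living end, rate k5*[living end]*[free monomer] (k5 = 0.487 /M/s)

- violet: free monomer 30 mM; initiator 0.15 mM; time 6.0 h
- ochre: free monomer 30 mM; initiator 0.30 mM; time 6.0 h

- a step written with two of one species runs at k times the square of its concentration and takes two of it each time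
- the average divides the monomer in chains by the number of chains begun, living and dead together
- run time (violet): 6.0 h

- which of the two ends with the longer chains by the average number of monomer units in a chain (chains begun, living or dead) ("neither" if they lie within 10%) (violet / ochre / neither)
- average number of monomer units in a chain (chains begun, living or dead) at the end, violet
- average number of monomer units in a chain (chains begun, living or dead) at the end, ochre

**Bench rule.** I first counted chains begun as the initiator charge, which at full uptake gave 200 units in violet and 100 in ochre. At equal uptake, that made ochre half as long as violet.

**The border.** The rule needs capture by free monomer to outrun self-reaction of initiator, so I took the starting ratio of self-reaction to capture. It came to 11.9 in violet and 23.9 in ochre , so the rule failed in both. With free monomer held at its charge, the two losses integrate to the logarithm of one plus the ratio, divided by the ratio. This gave 21.4% in violet and 13.5% in ochre: the chain yield, the fraction of charged initiator that begins a chain. Doubling the initiator doubled the ratio, but by this reckoning chains begun grew by a factor of 1.26.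

**The length.** I held the chains at that number from the start. Free monomer then fell in pseudo-first-order fashion toward the fraction 7.26%, where growth and return from chains balance. I reckoned uptake at 26.6% of the charge in violet and 32.1% in ochre. My lengths were 248 for violet and 238 for ochre, so my answer was neither.

**The forecast.** It gave 238 for violet and 235 for ochre, hence neither, holding that “the extra monomer in ochre almost exactly offsets its extra chains”. My lengths stood above its .

**The flasks.** The simulation gave 237 for violet and 230 for ochre, so neither. In ochre at 2.87 h, free monomer had a half-life of 9.9 h toward chains against 24 d toward decomposition product. At 6.00 h, ochre held 30.8% of its charge in chains and 0.605% as decomposition product. Living ends then read 21.4% of the initiator charge in violet and 13.4% in ochre, beside chain yields of 21.4% and 13.5%. In a neighbour of ochre charged with 18 mM of free monomer, the ratio rose to 39.8 and the chain yield became 9.31%. Its living ends read 9.27% of the initiator charge at 6.00 h, and its chains averaged 136 units.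

(Its constants are made up; the flask was simulated.)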